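**Plan**
1. Target: (3R)-8-hydroxy-6-methoxy-3-(6-oxoundecyl)-3,4-dihydroisocoumarin, with benzene ring A, δ-lactone ring B (C1, O2, C3, C4, C4a, C8a) and a chain C1'–C11' carrying the ketone at C6'.
2. Feature used: C3 is a secondary carbinol carbon bonded to O2, to the benzylic C4 methylene and to C1'. It therefore maps onto the carbonyl carbon of an arylacetaldehyde that accepts the whole chain as a nucleophile.
3. Retrosynthetic cuts, in order: the C8 hydroxyl back to a methyl ether; the lactone bond C1–O2 and the C6' ketone back to a dioxolane; the bond C3–C1'; then, in the arene fragment, the aldehyde back to an allyl group, the aryl–allyl bond C4a–C4 and the carboxyl carbon on C8a; in the chain, the carbon–metal bond at C1' back to a terminal alkene and the bond C5'–C6'.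
4. Forward: ring A is bought. The arene fragment (steps 1–5) and the chain fragment (steps 6–8) are made separately. In step 9 the chain borane is converted in the flask into the dialkylzinc, which is joined at C3 without ring closure. Ring B closes in step 10, and O-demethylation at C8 finishes the route in step 11.
5. Stereochemistry: the only stereocentre, C3, is set in step 9 by the (1S,2S)-bis(trifluoromethanesulfonamide) ligand on titanium (alkyl delivery to the Re face gives R), and no later step breaks a bond at C3.

Key step: step 9

Remark: metal alkoxides, carboxylates and boron aryloxides that are only protonated on work-up are counted as the product of their step and carry no number of their own.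
Remark: the sense of induction is assumed to be the one established for this catalyst class with aldehydes RCH2CHO ((1R,2R)-ligand, Si-face attack); if it proved reversed for the arylacetaldehyde used here, the (1R,2R)-ligand would be used instead.

**Route**

Step 1
Reactants: 1 1-bromo-3,5-dimethoxybenzene
Product: 3 2-bromo-4,6-dimethoxybenzaldehyde, via iminium chloride 2 (not isolated)
Conditions: POCl3 (2 equiv.), DMF, 0 °C → 90 °C; then ice-water, rt
Reagents that add atoms: N,N-dimethylformamide, CN(C)C=O (formyl carbon); water, O (aldehyde oxygen)
Why: Vilsmeier–Haack formylation, in which the chloroiminium ion from DMF and POCl3 should attack the ring carbon next to bromine (ortho to one methoxy group, para to the other and less crowded than the carbon between the two methoxy groups), the iminium salt being hydrolysed to the aldehyde on aqueous work-up.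

Step 2
Reactants: 3 2-bromo-4,6-dimethoxybenzaldehyde
Product: 4 2-bromo-4,6-dimethoxybenzoic acid
Conditions: NaClO2, NaH2PO4, 2-methylbut-2-ene, tBuOH–H2O, rt
Reagents that add atoms: sodium chlorite, [Na+].[O-]Cl=O
Why: Pinnick oxidation converts hindered aromatic aldehydes into acids under buffered conditions that leave the aryl bromide alone, while 2-methylbut-2-ene traps the hypochlorous acid that could otherwise chlorinate the electron-rich ring.

Step 3
Reactants: 4 2-bromo-4,6-dimethoxybenzoic acid
Product: 5 methyl 2-bromo-4,6-dimethoxybenzoate
Conditions: MeI, K2CO3, DMF, rt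
Reagents that add atoms: iodomethane, CI
Why: O-alkylation of the carboxylate (SN2 on iodomethane) avoids the slow Fischer esterification of a benzoic acid with two ortho substituents.

Step 4
Reactants: 5 methyl 2-bromo-4,6-dimethoxybenzoate; 6 allylboronic acid pinacol ester
Product: 7 methyl 2,4-dimethoxy-6-(prop-2-en-1-yl)benzoate
Conditions: Pd(PPh3)4 (5 mol%), CsF (3 equiv.), THF, reflux
Reagents that add atoms: none
Why: Suzuki–Miyaura allylation, in which zerovalent palladium inserts into the C–Br bond activated by the ortho ester and the fluoride-activated allylboronate transfers the allyl group, the mild non-hydroxide base limiting migration of the double bond into conjugation.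

Step 5
Reactants: 7 methyl 2,4-dimethoxy-6-(prop-2-en-1-yl)benzoate
Product: 9 methyl 2,4-dimethoxy-6-(2-oxoethyl)benzoate, via diol 8 (not isolated)
Conditions: OsO4 (2 mol%), NaIO4 (4 equiv.), 2,6-lutidine (2 equiv.), 1,4-dioxane–H2O (3:1), rt
Reagents that add atoms: osmium tetroxide, O=[Os](=O)(=O)=O (oxygen donor, restored by periodate); sodium periodate, [Na+].[O-]I(=O)(=O)=O
Why: Lemieux–Johnson oxidation, in which catalytic OsO4 dihydroxylates the terminal alkene and periodate cleaves the diol, with 2,6-lutidine suppressing over-oxidation so that the arylacetaldehyde can be extracted and used at once without chromatography on acidic media.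

Step 6
Reactants: 10 5-bromopent-1-ene; 11 hexanoyl chloride
Product: 13 undec-10-en-6-one, via pent-4-enylmagnesium bromide 12 (not isolated)
Conditions: Mg, THF, rt → 40 °C; then 11, Fe(acac)3 (3 mol%), THF, −78 °C
Reagents that add atoms: none
Why: Iron-catalysed acylation of a Grignard reagent by an acid chloride is much faster at −78 °C than addition of the Grignard reagent to the ketone formed, so the reaction should stop at the ketone and form the C5'–C6' bond in one operation.

Step 7
Reactants: 13 undec-10-en-6-one
Product: 14 2-pentyl-2-(pent-4-en-1-yl)-1,3-dioxolane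
Conditions: ethylene glycol (3 equiv.), pTsOH·H2O (5 mol%), toluene, reflux, Dean–Stark trap
Reagents that add atoms: ethane-1,2-diol, OCCO
Why: Acid-catalysed ketalisation driven by azeotropic removal of water masks the ketone as a dioxolane that is inert to boranes and organozinc reagents.

Step 8
Reactants: 14 2-pentyl-2-(pent-4-en-1-yl)-1,3-dioxolane
Product: 15 diethyl[5-(2-pentyl-1,3-dioxolan-2-yl)pentyl]borane
Conditions: Et2BH (1.05 equiv., made in the flask from BH3·SMe2 and Et3B, 1:2), neat, 0 °C → rt; volatiles removed in vacuo; crude 15 kept under argon and used at once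
Reagents that add atoms: diethylborane, CCBCC
Why: Anti-Markovnikov hydroboration of the terminal alkene places boron on the terminal carbon and gives a trialkylborane with one primary alkyl group that can later be passed to zinc, the dioxolane being inert to the dialkylborane.

Step 9
Reactants: 9 methyl 2,4-dimethoxy-6-(2-oxoethyl)benzoate; 15 diethyl[5-(2-pentyl-1,3-dioxolan-2-yl)pentyl]borane
Product: 17 methyl 2-[(2R)-2-hydroxy-7-(2-pentyl-1,3-dioxolan-2-yl)heptyl]-4,6-dimethoxybenzoate, via dialkylzinc 16 (not isolated)
Conditions: 15 (4 equiv.), Et2Zn (2 equiv. per boron), neat, 0 °C, 30 min; Et3B and excess Et2Zn removed in vacuo (twice); then toluene, (1S,2S)-1,2-bis(trifluoromethanesulfonamido)cyclohexane (8 mol%), Ti(OiPr)4 (2 equiv.), −20 °C, 9 (1 equiv.); then sat. aq. NH4Cl, −20 °C → rt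
Reagents that add atoms: none
Why: Boron–zinc exchange first moves the primary alkyl group of two molecules of 15 onto one zinc atom, and pumping off Et3B and excess Et2Zn leaves salt-free dialkylzinc 16; the complex of tetravalent titanium formed from the bis-sulfonamide and Ti(OiPr)4 then binds the aldehyde carbonyl of 9, and one alkyl group of 16 passes from zinc through titanium to the carbonyl carbon, forming the C3–C1' bond and a metal alkoxide that is protonated on work-up. The closest known reaction type is the Ti(OiPr)4/bis-triflamide catalysed enantioselective addition of functionalised dialkylzinc reagents, made by hydroboration and boron–zinc exchange, to aliphatic aldehydes. No ring closes in this step: the methyl ester, flanked by two ortho substituents, should stay untouched at −20 °C and the cold quench should deliver the open hydroxy ester, while partial lactonisation on handling would do no harm because step 10 closes ring B in any case. The new stereocentre C3 is controlled by the ligand alone, the (1S,2S)-enantiomer being expected to send the alkyl group to the Re face of the aldehyde, which gives the (R)-carbinol because the CH2Ar group outranks the incoming chain. The step needs chemoselectivity for the aldehyde over the ester and must avoid enolisation of the acidic arylacetaldehyde; both are secured by the low basicity of the zinc and titanium species, while the dioxolane keeps the chain ketone protected. Four equivalents of 15 (two of 16) are used because only one alkyl group per zinc is transferred readily, which is affordable for a three-step fragment.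

Step 10
Reactants: 17 methyl 2-[(2R)-2-hydroxy-7-(2-pentyl-1,3-dioxolan-2-yl)heptyl]-4,6-dimethoxybenzoate
Product: 18 (3R)-6,8-dimethoxy-3-(6-oxoundecyl)-3,4-dihydro-1H-isochromen-1-one
Conditions: pTsOH·H2O (0.3 equiv.), THF–H2O (5:1), 60 °C
Reagents that add atoms: water, O (ketone oxygen)
Why: Acid-catalysed lactonisation (intramolecular transesterification closing the six-membered ring B by attack of the C3 hydroxyl on the ester carbonyl) runs alongside hydrolysis of the dioxolane, and since the C3–O bond is never broken the configuration is retained.

Step 11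
Reactants: 18 (3R)-6,8-dimethoxy-3-(6-oxoundecyl)-3,4-dihydro-1H-isochromen-1-one
Product: 19 (3R)-8-hydroxy-6-methoxy-3-(6-oxoundecyl)-3,4-dihydro-1H-isochromen-1-one
Conditions: BCl3 (2.5 equiv., 1 M in CH2Cl2), CH2Cl2, −78 → 0 °C; then H2O
Reagents that add atoms: none
Why: Chelation-directed ether cleavage, in which BCl3 bridges the lactone carbonyl and the peri methoxy oxygen at C8 so that chloride removes only that methyl group, leaving the C6 methoxy group, the lactone, the chain ketone and C3 untouched.

**Compound list**
1 | 1-bromo-3,5-dimethoxybenzene | COc1cc(Br)cc(OC)c1 | starting material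
2 | N-[(2-bromo-4,6-dimethoxyphenyl)methylidene]-N-methylmethanaminium chloride | C[N+](C)=Cc1c(Br)cc(OC)cc1OC.[Cl-] | intermediate
3 | 2-bromo-4,6-dimethoxybenzaldehyde | O=Cc1c(Br)cc(OC)cc1OC | intermediate
4 | 2-bromo-4,6-dimethoxybenzoic acid | OC(=O)c1c(Br)cc(OC)cc1OC | intermediate
5 | methyl 2-bromo-4,6-dimethoxybenzoate | COC(=O)c1c(Br)cc(OC)cc1OC | intermediate
6 | allylboronic acid pinacol ester (2-allyl-4,4,5,5-tetramethyl-1,3,2-dioxaborolane) | C=CCB1OC(C)(C)C(C)(C)O1 | starting material
7 | methyl 2,4-dimethoxy-6-(prop-2-en-1-yl)benzoate | COC(=O)c1c(CC=C)cc(OC)cc1OC | intermediate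
8 | methyl 2-(2,3-dihydroxypropyl)-4,6-dimethoxybenzoate (racemic) | COC(=O)c1c(CC(O)CO)cc(OC)cc1OC | intermediate
9 | methyl 2,4-dimethoxy-6-(2-oxoethyl)benzoate | COC(=O)c1c(CC=O)cc(OC)cc1OC | intermediate
10 | 5-bromopent-1-ene | C=CCCCBr | starting material
11 | hexanoyl chloride | CCCCCC(=O)Cl | starting material
12 | pent-4-en-1-ylmagnesium bromide | C=CCCC[Mg]Br | intermediate
13 | undec-10-en-6-one | CCCCCC(=O)CCCC=C | intermediate
14 | 2-pentyl-2-(pent-4-en-1-yl)-1,3-dioxolane | CCCCCC1(OCCO1)CCCC=C | intermediate
15 | diethyl[5-(2-pentyl-1,3-dioxolan-2-yl)pentyl]borane | CCCCCC1(OCCO1)CCCCCB(CC)CC | intermediate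
16 | bis[5-(2-pentyl-1,3-dioxolan-2-yl)pentyl]zinc (formed in the flask in step 9) | CCCCCC1(OCCO1)CCCCC[Zn]CCCCCC1(OCCO1)CCCCC | intermediate
17 | methyl 2-[(2R)-2-hydroxy-7-(2-pentyl-1,3-dioxolan-2-yl)heptyl]-4,6-dimethoxybenzoate | CCCCCC1(OCCO1)CCCCC[C@@H](O)Cc1cc(OC)cc(OC)c1C(=O)OC | intermediate
18 | (3R)-6,8-dimethoxy-3-(6-oxoundecyl)-3,4-dihydro-1H-isochromen-1-one | CCCCCC(=O)CCCCC[C@@H]1Cc2cc(OC)cc(OC)c2C(=O)O1 | intermediate
19 | (3R)-8-hydroxy-6-methoxy-3-(6-oxoundecyl)-3,4-dihydro-1H-isochromen-1-one | CCCCCC(=O)CCCCC[C@@H]1Cc2cc(OC)cc(O)c2C(=O)O1 | target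

**Summary**
Total step count: 11.
Longest linear sequence: 8 steps (steps 1–5, then 9–11, from compound 1); the chain branch contributes steps 6–8.

**Steps most likely to fail**

Step 9. The risks are incomplete boron–zinc exchange that leaves ethylzinc species able to transfer ethyl in competition with the chain, enolisation and aldol self-condensation of the arylacetaldehyde before alkyl transfer, and insufficient facial selectivity. The fallback sets out from 7 and comes back at 18; it gives up the carbonyl addition and takes the configuration from a resolved epoxide. Alkene 7 would be epoxidised with mCPBA (CH2Cl2, NaHCO3) to racemic methyl 2,4-dimethoxy-6-(oxiran-2-ylmethyl)benzoate F1. Hydrolytic kinetic resolution with the chiral (salen)Co(OAc) complex, [N,N'-bis(3,5-di-tert-butylsalicylidene)cyclohexane-1,2-diaminato]cobalt acetate, in the enantiomeric form that consumes the (R)-epoxide, and 0.55 equiv. of water should leave methyl 2,4-dimethoxy-6-[(2S)-oxiran-2-ylmethyl]benzoate F2. Copper-catalysed opening at the terminal carbon with commercial but-3-enylmagnesium bromide (CuI, THF, −30 °C) should give methyl 2-[(2R)-2-hydroxyhept-6-en-1-yl]-4,6-dimethoxybenzoate F3, and pTsOH in CH2Cl2 should close ring B to (3R)-6,8-dimethoxy-3-(pent-4-en-1-yl)-3,4-dihydro-1H-isochromen-1-one F4. Cross-metathesis with commercial oct-1-en-3-one (second-generation Hoveyda–Grubbs catalyst, CH2Cl2, 40 °C) should give (3R)-6,8-dimethoxy-3-[(4E)-6-oxoundec-4-en-1-yl]-3,4-dihydro-1H-isochromen-1-one F5, and hydrogenation (H2, Pd/C, EtOAc) returns to 18.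

Step 8. The risks are that the reagent written as Et2BH is an equilibrating mixture of ethylboranes, so that boranes carrying two chains or residual B–H bonds may form, and that the air-sensitive crude borane cannot be purified, so any such impurity passes into the zinc reagent. The fallback sets out from 14 and comes back at 16, which it reaches by iodine–zinc exchange from a purified iodide in place of boron–zinc exchange. Hydroboration of 14 with 9-BBN (THF, rt) should give 9-[5-(2-pentyl-1,3-dioxolan-2-yl)pentyl]-9-borabicyclo[3.3.1]nonane F6, which would be oxidised in the same flask (NaOH, H2O2) to 5-(2-pentyl-1,3-dioxolan-2-yl)pentan-1-ol F7. Iodination (I2, PPh3, imidazole, CH2Cl2) should give 2-(5-iodopentyl)-2-pentyl-1,3-dioxolane F8, a storable precursor that can be chromatographed. Treatment with neat Et2Zn and catalytic CuI at 50 °C, followed by evaporation of iodoethane and excess Et2Zn, should give 16, which then enters the titanium-catalysed addition of step 9 directly.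

Step 5. The risks are over-oxidation of the aldehyde as it forms in the oxidising aqueous medium, its self-condensation, and losses during isolation. The fallback sets out from 5 and comes back at 9 without any oxidant. Suzuki–Miyaura coupling of 5 with commercial (E)-2-(2-ethoxyvinyl)-4,4,5,5-tetramethyl-1,3,2-dioxaborolane (Pd(PPh3)4, aq. K2CO3, 1,4-dioxane, 80 °C) should give methyl 2-[(E)-2-ethoxyethenyl]-4,6-dimethoxybenzoate F9. Brief hydrolysis of the enol ether (2 M aq. HCl, THF, 0 °C) should release aldehyde 9 directly before its use in step 9.

**Further compounds**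
F1 | step 9 | methyl 2,4-dimethoxy-6-(oxiran-2-ylmethyl)benzoate (racemic) | COC(=O)c1c(CC2CO2)cc(OC)cc1OC
F2 | step 9 | methyl 2,4-dimethoxy-6-[(2S)-oxiran-2-ylmethyl]benzoate | COC(=O)c1c(C[C@H]2CO2)cc(OC)cc1OC
F3 | step 9 | methyl 2-[(2R)-2-hydroxyhept-6-en-1-yl]-4,6-dimethoxybenzoate | C=CCCC[C@@H](O)Cc1cc(OC)cc(OC)c1C(=O)OC
F4 | step 9 | (3R)-6,8-dimethoxy-3-(pent-4-en-1-yl)-3,4-dihydro-1H-isochromen-1-one | C=CCCC[C@@H]1Cc2cc(OC)cc(OC)c2C(=O)O1
F5 | step 9 | (3R)-6,8-dimethoxy-3-[(4E)-6-oxoundec-4-en-1-yl]-3,4-dihydro-1H-isochromen-1-one | CCCCCC(=O)/C=C/CCC[C@@H]1Cc2cc(OC)cc(OC)c2C(=O)O1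
F6 | step 8 | 9-[5-(2-pentyl-1,3-dioxolan-2-yl)pentyl]-9-borabicyclo[3.3.1]nonane | CCCCCC1(OCCO1)CCCCCB1C2CCCC1CCC2
F7 | step 8 | 5-(2-pentyl-1,3-dioxolan-2-yl)pentan-1-ol | CCCCCC1(OCCO1)CCCCCO
F8 | step 8 | 2-(5-iodopentyl)-2-pentyl-1,3-dioxolane | CCCCCC1(OCCO1)CCCCCI
F9 | step 5 | methyl 2-[(E)-2-ethoxyethenyl]-4,6-dimethoxybenzoate | CCO/C=C/c1cc(OC)cc(OC)c1C(=O)OC
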